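**Retrosynthetic overview**
1. Ring atoms are numbered as in cyclohexa-2,5-dien-1-one (C1 = C=O, C2 = propenyl carbon, C4 = quaternary C–O, C5 = ring C–OMe, C6 = ring CH between C5 and C1); the last disconnection, 13 ⇒ 12, is O-methylation at C4.
2. Enabling feature: in the vinylogous ester O=C1–C6H=C5(OMe) of the dienone ring (ring A), the methoxy carbon C5 is bonded directly to the oxygen-bearing quaternary C4. C5 is therefore taken back to a methyl ester on C4 and C6 to a phosphorus ylide carbon, and the C5=C6 bond closes ring A by ester olefination with the ester OMe kept.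
3. The keto ylide is stored as butenolide 10 (temporary ring B, O–C1(=O)–C2=C3–C4): the C4 oxygen holds C1 and fixes the cis C2=C3 geometry. Ph3P=CH2 opens ring B and the resulting ylide closes ring A (order of rings: B in step 4, B → A in step 6).
4. 10 ⇐ α-stannyl butenolide 8 + (E)-1-bromopropene (Stille); 8 ⇐ γ-hydroxy ynoate 6 (syn-hydrostannation, lactonization); 6 ⇐ α-keto ester 4 + methyl propiolate (enantioselective alkynylation, sets C4); 4 ⇐ veratraldehyde + 2-oxobutanoic acid.

Key step: step 6

Assumption: in step 3 the antipode of the chiral zinc ligand that delivers the alkynyl group to the Re face of the ketone of 4 is used (this gives (R)-6 and hence (S)-13); which antipode that is has to be fixed in the first run.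

**Step 1**
Reactants: 1 3,4-dimethoxybenzaldehyde; 2 2-oxobutanoic acid
Product: 3 (E)-4-(3,4-dimethoxyphenyl)-3-methyl-2-oxobut-3-enoic acid
Conditions: KOH, MeOH–H2O, 0 °C → rt; then aq. HCl
Reagents that add atoms: none
Why: Claisen–Schmidt-type aldol condensation of the methylene group of the α-keto acid with the non-enolizable aldehyde should give the thermodynamically preferred (E)-enone, with the aryl group trans to the keto acid carbonyl.

**Step 2**
Reactants: 3 (E)-4-(3,4-dimethoxyphenyl)-3-methyl-2-oxobut-3-enoic acid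
Product: 4 methyl (E)-4-(3,4-dimethoxyphenyl)-3-methyl-2-oxobut-3-enoate
Conditions: MeI, KHCO3, DMF, rt
Reagents that add atoms: iodomethane, CI
Why: Carboxylate O-alkylation under weakly basic conditions should esterify the acid without touching the enone or the activated ketone.

**Step 3**
Reactants: 4 methyl (E)-4-(3,4-dimethoxyphenyl)-3-methyl-2-oxobut-3-enoate; 5 methyl propiolate
Product: 6 dimethyl (R)-4-[(E)-1-(3,4-dimethoxyphenyl)prop-1-en-2-yl]-4-hydroxypent-2-ynedioate
Conditions: Me2Zn, ProPhenol-type ligand (2,6-bis{[2-(hydroxydiphenylmethyl)pyrrolidin-1-yl]methyl}-4-methylphenol, 20 mol %), PhMe, 0 °C → rt; then 1 M HCl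
Reagents that add atoms: none
Why: Catalytic enantioselective addition of the alkynylzinc formed from methyl propiolate and Me2Zn to the two-point-binding α-keto ester should set the only stereocenter by Re-face delivery under control of the chiral dinuclear zinc catalyst, with 1,2-addition favoured over 1,4-addition by the α-branched enone.

**Step 4**
Reactants: 6 dimethyl (R)-4-[(E)-1-(3,4-dimethoxyphenyl)prop-1-en-2-yl]-4-hydroxypent-2-ynedioate
Product: 8 methyl (S)-2-[(E)-1-(3,4-dimethoxyphenyl)prop-1-en-2-yl]-5-oxo-4-(tributylstannyl)-2,5-dihydrofuran-2-carboxylate, via open-chain vinylstannane 7 (not isolated)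
Conditions: Bu3SnH, Pd(PPh3)4 (2 mol %), THF, 0 °C → rt; then PPTS (cat.), PhMe, 40 °C
Reagents that add atoms: tributyltin hydride, CCCC[SnH](CCCC)CCCC
Why: Syn-hydrostannation of an alkynoate under zerovalent palladium catalysis should place tin α to the ester and hydrogen on the β-carbon, so that the carbinol carbon and the ester are cis and the tertiary hydroxyl lactonizes to the butenolide; the stereocenter is not touched (the descriptor changes only because the priorities change).

**Step 5**
Reactants: 8 methyl (S)-2-[(E)-1-(3,4-dimethoxyphenyl)prop-1-en-2-yl]-5-oxo-4-(tributylstannyl)-2,5-dihydrofuran-2-carboxylate; 9 (E)-1-bromoprop-1-ene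
Product: 10 methyl (S)-2-[(E)-1-(3,4-dimethoxyphenyl)prop-1-en-2-yl]-5-oxo-4-[(E)-prop-1-en-1-yl]-2,5-dihydrofuran-2-carboxylate
Conditions: Pd(PPh3)4 (5 mol %), CuI (10 mol %), CsF, DMF, 45 °C, sealed tube
Reagents that add atoms: none
Why: Stille cross-coupling of the α-stannyl butenolide with the vinyl bromide, accelerated by copper iodide and fluoride, should proceed with retention at both sp2 carbons and so deliver the (E)-propenyl group.

**Step 6**
Reactants: 10 methyl (S)-2-[(E)-1-(3,4-dimethoxyphenyl)prop-1-en-2-yl]-5-oxo-4-[(E)-prop-1-en-1-yl]-2,5-dihydrofuran-2-carboxylate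
Product: 12 (S)-4-[(E)-1-(3,4-dimethoxyphenyl)prop-1-en-2-yl]-4-hydroxy-5-methoxy-2-[(E)-prop-1-en-1-yl]cyclohexa-2,5-dien-1-one, via hydroxy keto ylide 11 (not isolated)
Conditions: Ph3PCH3Br, KHMDS, THF, 0 °C; 10 added at −78 °C → rt; then PhMe, 100 °C
Reagents that add atoms: methylenetriphenylphosphorane, C=P(c1ccccc1)(c1ccccc1)c1ccccc1 (made in the flask from methyltriphenylphosphonium bromide, C[P+](c1ccccc1)(c1ccccc1)c1ccccc1.[Br-], and KHMDS)
Why: Ph3P=CH2 should add to the lactone carbonyl of 10 (C1), the tetrahedral adduct should collapse by expelling the tertiary α-ester alkoxide (the C4 oxygen), and proton transfer from the acylmethylphosphonium to that alkoxide gives the neutral hydroxy keto ylide 11, in which the cis C2=C3 geometry inherited from the butenolide holds the ylide carbon (C6) next to the methyl ester (C5); on heating C6 attacks the ester carbonyl and [2+2] addition/cycloreversion expels Ph3P=O, leaving the ester methoxy group on C5 as the enol ether. The closest known reaction types are the acylation of non-stabilized phosphorus ylides by lactones to ω-hydroxy acyl ylides and the intramolecular Wittig olefination of ester carbonyls by carbonyl-stabilized ylides (tetronates from α-hydroxy esters, chromones from aryl esters). Ring A closes in a 6-exo-trig mode (ylide carbon onto the ester C=O) while the five-membered lactone is opened, so the step is a net furanone-to-cyclohexadienone ring transformation that also brings in the last ring carbon. No stereocenter is formed: C4 was set in step 3, it is quaternary and none of its four bonds is broken, since the lactone is cleaved at the acyl C–O bond. The step needs chemoselectivity for the lactone carbonyl over the methyl ester and over conjugate addition, which should be secured by the higher acyl-transfer reactivity of the butenolide, the neopentyl position of the ester and the fully substituted C4 next to the β-carbon. The regiochemistry of the vinylogous ester is fixed by construction, because C1 enters as the ketone and C5 keeps its methoxy group, which a Claisen condensation followed by O-methylation of the resulting 1,3-dione could not guarantee.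

**Step 7**
Reactants: 12 (S)-4-[(E)-1-(3,4-dimethoxyphenyl)prop-1-en-2-yl]-4-hydroxy-5-methoxy-2-[(E)-prop-1-en-1-yl]cyclohexa-2,5-dien-1-one
Product: 13 (S)-4-[(E)-1-(3,4-dimethoxyphenyl)prop-1-en-2-yl]-4,5-dimethoxy-2-[(E)-prop-1-en-1-yl]cyclohexa-2,5-dien-1-one
Conditions: NaH, MeI, THF–DMF, 0 °C → rt
Reagents that add atoms: iodomethane, CI
Why: Williamson etherification of the tertiary p-quinol alkoxide with MeI should give the methyl ether; C4 is quaternary and cannot epimerize, and the dienone carries no acidic C–H.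

**Compound list**
1 | 3,4-dimethoxybenzaldehyde (veratraldehyde) | COc1ccc(C=O)cc1OC | starting material
2 | 2-oxobutanoic acid | CCC(=O)C(=O)O | starting material
3 | (E)-4-(3,4-dimethoxyphenyl)-3-methyl-2-oxobut-3-enoic acid | OC(=O)C(=O)/C(C)=C/c1ccc(OC)c(OC)c1 | intermediate
4 | methyl (E)-4-(3,4-dimethoxyphenyl)-3-methyl-2-oxobut-3-enoate | COC(=O)C(=O)/C(C)=C/c1ccc(OC)c(OC)c1 | intermediate
5 | methyl propiolate (methyl prop-2-ynoate) | C#CC(=O)OC | starting material
6 | dimethyl (R)-4-[(E)-1-(3,4-dimethoxyphenyl)prop-1-en-2-yl]-4-hydroxypent-2-ynedioate | COC(=O)C#C[C@](O)(/C(C)=C/c1ccc(OC)c(OC)c1)C(=O)OC | intermediate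
7 | dimethyl (2E,4S)-4-[(E)-1-(3,4-dimethoxyphenyl)prop-1-en-2-yl]-4-hydroxy-2-(tributylstannyl)pent-2-enedioate (open-chain vinylstannane) | CCCC[Sn](CCCC)(CCCC)/C(=C/[C@](O)(/C(C)=C/c1ccc(OC)c(OC)c1)C(=O)OC)C(=O)OC | intermediate
8 | methyl (S)-2-[(E)-1-(3,4-dimethoxyphenyl)prop-1-en-2-yl]-5-oxo-4-(tributylstannyl)-2,5-dihydrofuran-2-carboxylate | CCCC[Sn](CCCC)(CCCC)C1=C[C@](OC1=O)(/C(C)=C/c2ccc(OC)c(OC)c2)C(=O)OC | intermediate
9 | (E)-1-bromoprop-1-ene | C/C=C/Br | starting material
10 | methyl (S)-2-[(E)-1-(3,4-dimethoxyphenyl)prop-1-en-2-yl]-5-oxo-4-[(E)-prop-1-en-1-yl]-2,5-dihydrofuran-2-carboxylate | C/C=C/C1=C[C@](OC1=O)(/C(C)=C/c2ccc(OC)c(OC)c2)C(=O)OC | intermediate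
11 | methyl (2S,3Z)-2-[(E)-1-(3,4-dimethoxyphenyl)prop-1-en-2-yl]-2-hydroxy-5-oxo-4-[(E)-prop-1-en-1-yl]-6-(triphenylphosphoranylidene)hex-3-enoate (hydroxy keto ylide) | C/C=C/C(=C/[C@](O)(/C(C)=C/c1ccc(OC)c(OC)c1)C(=O)OC)C(=O)C=P(c1ccccc1)(c1ccccc1)c1ccccc1 | intermediate
12 | (S)-4-[(E)-1-(3,4-dimethoxyphenyl)prop-1-en-2-yl]-4-hydroxy-5-methoxy-2-[(E)-prop-1-en-1-yl]cyclohexa-2,5-dien-1-one | C/C=C/C1=C[C@](O)(/C(C)=C/c2ccc(OC)c(OC)c2)C(OC)=CC1=O | intermediate
13 | (S)-4-[(E)-1-(3,4-dimethoxyphenyl)prop-1-en-2-yl]-4,5-dimethoxy-2-[(E)-prop-1-en-1-yl]cyclohexa-2,5-dien-1-one | C/C=C/C1=C[C@](OC)(/C(C)=C/c2ccc(OC)c(OC)c2)C(OC)=CC1=O | target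

**Total step count:** 7
**Longest linear sequence:** 7 steps (1 → 3 → 4 → 6 → 8 → 10 → 12 → 13)

**Steps most likely to fail**

1. Step 6. The ylide may be misdirected (attack of Ph3P=CH2 at the methyl ester or at the β-carbon of the butenolide instead of the lactone carbonyl), or the opened ylide may revert to the lactone before it olefinates the hindered ester. The fallback sets out from 6 and comes back at 13; it removes the second reactive acyl group and the free hydroxyl before the ylide is made.
 - The tertiary hydroxyl of 6 is methylated first (MeI, Ag2O, MeCN) to give dimethyl (R)-4-[(E)-1-(3,4-dimethoxyphenyl)prop-1-en-2-yl]-4-methoxypent-2-ynedioate F1.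
 - Hydrostannation as in step 4 now stops at the open-chain stage, because no hydroxyl is left to lactonize, and gives the (2E,4S)-4-methoxy-2-(tributylstannyl)pent-2-enedioate F2.
 - Stille coupling with 9 as in step 5 gives the (2Z,4S)-4-methoxy-2-[(E)-propenyl]pent-2-enedioate F3.
 - The accessible dienoate ester is saponified selectively (Me3SnOH, 1,2-dichloroethane, 70 °C), the neopentyl α-methoxy ester being spared, to give the (2Z,4S)-monoacid F4.
 - 1,1'-Carbonyldiimidazole converts F4 into the acyl imidazolide F5, the only acyl group that should react with Ph3P=CH2 (2 equiv, THF, −78 °C → rt); this gives the methoxy keto ylide F6, the O-methyl analogue of 11.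
 - Heating (PhMe, 100 °C) should close F6 by the same ester olefination directly to 13.

2. Step 3. Facial selectivity may be insufficient, or the propiolate may undergo conjugate addition or oligomerization under the zinc conditions. The fallback sets out from 4 and comes back at 6; it uses a well-behaved alkyne donor and builds the ester carbon afterwards.
 - Zinc-mediated enantioselective alkynylation of 4 with trimethylsilylacetylene (Zn(OTf)2, Et3N, chiral amino alcohol ligand, PhMe) gives methyl (R,E)-4-(3,4-dimethoxyphenyl)-2-hydroxy-3-methyl-2-[(trimethylsilyl)ethynyl]but-3-enoate F7.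
 - K2CO3 in MeOH removes the silyl group and gives methyl (S,E)-4-(3,4-dimethoxyphenyl)-2-ethynyl-2-hydroxy-3-methylbut-3-enoate F8 (same spatial arrangement; the descriptor changes with the priorities).
 - Oxidative methoxycarbonylation of the terminal alkyne (PdCl2 cat., CuCl2, NaOAc, CO 1 atm, MeOH, rt) returns to 6.

3. Step 5. Transmetalation of the hindered α-stannyl butenolide may be slow, with protodestannylation, loss of the volatile bromide or erosion of the propenyl geometry. The fallback sets out from 8 and comes back at 10; it exchanges the roles of the coupling partners.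
 - Iododestannylation (I2, CH2Cl2, 0 °C) gives methyl (S)-2-[(E)-1-(3,4-dimethoxyphenyl)prop-1-en-2-yl]-4-iodo-5-oxo-2,5-dihydrofuran-2-carboxylate F9.
 - Suzuki–Miyaura coupling of F9 with commercial (E)-prop-1-enylboronic acid (PdCl2(dppf) cat., K3PO4, THF–H2O, 40 °C) returns to 10.

**Further compounds**
F1 | step 6 | dimethyl (R)-4-[(E)-1-(3,4-dimethoxyphenyl)prop-1-en-2-yl]-4-methoxypent-2-ynedioate | COC(=O)C#C[C@](OC)(/C(C)=C/c1ccc(OC)c(OC)c1)C(=O)OC
F2 | step 6 | dimethyl (2E,4S)-4-[(E)-1-(3,4-dimethoxyphenyl)prop-1-en-2-yl]-4-methoxy-2-(tributylstannyl)pent-2-enedioate | CCCC[Sn](CCCC)(CCCC)/C(=C/[C@](OC)(/C(C)=C/c1ccc(OC)c(OC)c1)C(=O)OC)C(=O)OC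
F3 | step 6 | dimethyl (2Z,4S)-4-[(E)-1-(3,4-dimethoxyphenyl)prop-1-en-2-yl]-4-methoxy-2-[(E)-prop-1-en-1-yl]pent-2-enedioate | C/C=C/C(=C/[C@](OC)(/C(C)=C/c1ccc(OC)c(OC)c1)C(=O)OC)C(=O)OC
F4 | step 6 | (2Z,4S)-4-[(E)-1-(3,4-dimethoxyphenyl)prop-1-en-2-yl]-4,5-dimethoxy-5-oxo-2-[(E)-prop-1-en-1-yl]pent-2-enoic acid | C/C=C/C(=C/[C@](OC)(/C(C)=C/c1ccc(OC)c(OC)c1)C(=O)OC)C(=O)O
F5 | step 6 | methyl (2S,3Z)-2-[(E)-1-(3,4-dimethoxyphenyl)prop-1-en-2-yl]-5-(1H-imidazol-1-yl)-2-methoxy-5-oxo-4-[(E)-prop-1-en-1-yl]pent-3-enoate | C/C=C/C(=C/[C@](OC)(/C(C)=C/c1ccc(OC)c(OC)c1)C(=O)OC)C(=O)n1ccnc1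
F6 | step 6 | methyl (2S,3Z)-2-[(E)-1-(3,4-dimethoxyphenyl)prop-1-en-2-yl]-2-methoxy-5-oxo-4-[(E)-prop-1-en-1-yl]-6-(triphenylphosphoranylidene)hex-3-enoate | C/C=C/C(=C/[C@](OC)(/C(C)=C/c1ccc(OC)c(OC)c1)C(=O)OC)C(=O)C=P(c1ccccc1)(c1ccccc1)c1ccccc1
F7 | step 3 | methyl (R,E)-4-(3,4-dimethoxyphenyl)-2-hydroxy-3-methyl-2-[(trimethylsilyl)ethynyl]but-3-enoate | C[Si](C)(C)C#C[C@](O)(/C(C)=C/c1ccc(OC)c(OC)c1)C(=O)OC
F8 | step 3 | methyl (S,E)-4-(3,4-dimethoxyphenyl)-2-ethynyl-2-hydroxy-3-methylbut-3-enoate | C#C[C@](O)(/C(C)=C/c1ccc(OC)c(OC)c1)C(=O)OC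
F9 | step 5 | methyl (S)-2-[(E)-1-(3,4-dimethoxyphenyl)prop-1-en-2-yl]-4-iodo-5-oxo-2,5-dihydrofuran-2-carboxylate | IC1=C[C@](OC1=O)(/C(C)=C/c2ccc(OC)c(OC)c2)C(=O)OC
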